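**Retrosynthetic overview**

1. Ring numbering used here: cyclohexene C1 (aroyl), C2 (chalcone aryl), C3=C4(CH3), C5H2, C6 (4-hydroxyphenyl). The target is 1S,2S,6S, so the C1 acyl group is trans to the C2 aryl group but cis to the C6 aryl group. A [4+2] of an (E)-chalcone cannot give this, so the ring is not made by cycloaddition.
2. End game: seven MOM ethers off; C1 ketone by oxidation of a carbinol; chalcone enone from aryl bromide → aryllithium + cinnamoyl Weinreb amide; aroyl arm by addition of an arylcerium to the C1 aldehyde.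
3. The cyclohexene, the only ring that is built, is closed by ring-closing metathesis at C3=C4; all four benzene rings are bought.
4. Key step: stereodivergent iridium/amine dual-catalytic α-allylation of a β-aryl aldehyde with a racemic aryl vinyl carbinol forms C1–C2 and sets both centres under catalyst control.
5. C6 comes from an organocatalytic malonate Michael addition to a 4-arylbutenone; the bromo carbinol comes from amide-base lithiation of 4-bromoresorcinol bis-MOM ether; the prenylated ring comes from two successive directed ortho-metalations of resorcinol bis-MOM ether.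

Assumption: the SMILES is taken exactly as drawn (1S,2S,6S); where a chiral catalyst is named by its outcome, the enantiomer (or pseudoenantiomer) that gives the stated configuration is meant.

**Route**

Step 1
Reactants: 1 (E)-4-(4-hydroxyphenyl)but-3-en-2-one
Product: 2 (E)-4-[4-(methoxymethoxy)phenyl]but-3-en-2-one
Conditions: MOMCl, i-Pr2NEt, CH2Cl2, 0 °C → rt
Reagents that add atoms: chloromethyl methyl ether (MOMCl), COCCl
Why: Phenol O-alkylation with an α-chloro ether; the MOM acetal survives organolithium, ylide and metathesis steps and leaves under mild acid at the end.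

Step 2
Reactants: 2 (E)-4-[4-(methoxymethoxy)phenyl]but-3-en-2-one; 3 dimethyl malonate
Product: 4 dimethyl 2-{(1S)-1-[4-(methoxymethoxy)phenyl]-3-oxobutyl}propanedioate
Conditions: cinchona-derived primary amine–thiourea organocatalyst (10 mol%, pseudoenantiomer giving the S adduct), PhCO2H (10 mol%), toluene, rt
Reagents that add atoms: none
Why: Organocatalytic asymmetric Michael addition: the primary amine activates the enone as an iminium ion and the thiourea/base unit delivers the malonate to one face, setting the benzylic centre (later ring C6) as S.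

Step 3
Reactants: 4 dimethyl 2-{(1S)-1-[4-(methoxymethoxy)phenyl]-3-oxobutyl}propanedioate
Product: 5 methyl (3S)-3-[4-(methoxymethoxy)phenyl]-5-oxohexanoate
Conditions: LiCl, H2O, DMSO, 150 °C
Reagents that add atoms: none
Why: Krapcho dealkoxycarbonylation under near-neutral conditions; the stereocentre is not acidic and is untouched.

Step 4
Reactants: 5 methyl (3S)-3-[4-(methoxymethoxy)phenyl]-5-oxohexanoate
Product: 6 methyl (3S)-3-[4-(methoxymethoxy)phenyl]-5-methylhex-5-enoate
Conditions: Ph3PCH3Br, KOt-Bu, THF, 0 °C → rt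
Reagents that add atoms: methyltriphenylphosphonium bromide, C[P+](c1ccccc1)(c1ccccc1)c1ccccc1.[Br-]
Why: Wittig methylenation is chemoselective for the methyl ketone over the ester and installs the 1,1-disubstituted alkene needed for ring closure.

Step 5
Reactants: 6 methyl (3S)-3-[4-(methoxymethoxy)phenyl]-5-methylhex-5-enoate
Product: 8 (3S)-3-[4-(methoxymethoxy)phenyl]-5-methylhex-5-enal, via aluminium hemiacetal 7 (not isolated)
Conditions: i-Bu2AlH (1.1 equiv), CH2Cl2, −78 °C; aqueous work-up
Reagents that add atoms: none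
Why: Partial ester reduction: the tetrahedral aluminium hemiacetal is stable at −78 °C and releases the aldehyde only on work-up.

Step 6
Reactants: 9 4-bromobenzene-1,3-diol
Product: 10 1-bromo-2,4-bis(methoxymethoxy)benzene
Conditions: MOMCl, i-Pr2NEt, CH2Cl2, 0 °C → rt
Reagents that add atoms: chloromethyl methyl ether (MOMCl), COCCl
Why: Double phenol O-alkylation; the two MOM groups later direct lithiation to the carbon between them.

Step 7
Reactants: 10 1-bromo-2,4-bis(methoxymethoxy)benzene; 11 prop-2-enal (acrolein)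
Product: 13 rac-1-[3-bromo-2,6-bis(methoxymethoxy)phenyl]prop-2-en-1-ol, via aryllithium 12 (not isolated)
Conditions: LiN(i-Pr)2, THF, −78 °C; then acrolein, −78 °C; H2O
Reagents that add atoms: none
Why: Directed ortho-metalation at the doubly MOM-flanked C–H (the amide base does not touch the C–Br bond, and Li is meta to Br so no aryne can form), then 1,2-addition to the enal; the carbinol is used as the racemate.

Step 8
Reactants: 14 benzene-1,3-diol (resorcinol)
Product: 15 1,3-bis(methoxymethoxy)benzene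
Conditions: MOMCl, i-Pr2NEt, CH2Cl2, 0 °C → rt
Reagents that add atoms: chloromethyl methyl ether (MOMCl), COCCl
Why: Double phenol O-alkylation gives the bis-MOM ether whose acetal oxygens direct both later metalations.

Step 9
Reactants: 15 1,3-bis(methoxymethoxy)benzene; 16 1-bromo-3-methylbut-2-ene (prenyl bromide)
Product: 18 1,3-bis(methoxymethoxy)-2-(3-methylbut-2-en-1-yl)benzene, via aryllithium 17 (not isolated)
Conditions: n-BuLi (1.1 equiv), THF, 0 °C → rt; CuBr·SMe2 (10 mol%), prenyl bromide, −78 → 0 °C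
Reagents that add atoms: none
Why: Directed ortho-metalation at the C–H between the two MOM ethers, then copper-catalysed allylic alkylation at the primary carbon of prenyl bromide, gives the linear 2-prenyl arene.

Step 10
Reactants: 19 2,4-dihydroxybenzaldehyde
Product: 20 2,4-bis(methoxymethoxy)benzaldehyde
Conditions: MOMCl, i-Pr2NEt, CH2Cl2, 0 °C → reflux
Reagents that add atoms: chloromethyl methyl ether (MOMCl), COCCl
Why: Phenol O-alkylation; heating is needed for the hydrogen-bonded ortho hydroxyl.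

Step 11
Reactants: 20 2,4-bis(methoxymethoxy)benzaldehyde; 21 diethyl {2-[methoxy(methyl)amino]-2-oxoethyl}phosphonate
Product: 22 (2E)-3-[2,4-bis(methoxymethoxy)phenyl]-N-methoxy-N-methylprop-2-enamide
Conditions: LiCl, DBU, MeCN, rt
Reagents that add atoms: none
Why: Horner–Wadsworth–Emmons olefination under Masamune–Roush conditions gives the E-enamide, which fixes the chalcone alkene geometry.

Step 12
Reactants: 8 (3S)-3-[4-(methoxymethoxy)phenyl]-5-methylhex-5-enal; 13 rac-1-[3-bromo-2,6-bis(methoxymethoxy)phenyl]prop-2-en-1-ol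
Product: 23 (2S,3S)-3-[3-bromo-2,6-bis(methoxymethoxy)phenyl]-2-{(1S)-1-[4-(methoxymethoxy)phenyl]-3-methylbut-3-en-1-yl}pent-4-enal
Conditions: [Ir(cod)Cl]2 (3 mol%), BINOL-derived N-dibenzo[b,f]azepinyl phosphoramidite–olefin ligand (12 mol%, enantiomer giving the 3S centre), (R)-2-{bis[3,5-bis(trifluoromethyl)phenyl][(trimethylsilyl)oxy]methyl}pyrrolidine (15 mol%), ZnBr2 (7.5 mol%), ClCH2CH2Cl, 25 °C
Reagents that add atoms: none
Why: Stereodivergent iridium/amine dual-catalytic α-allylation of an aldehyde: the allyl–iridium complex formed enantioconvergently from the racemic carbinol is attacked at its benzylic terminus (branched product), so the ligand fixes C3 (ring C2, S), while the (R)-diarylprolinol silyl ether shields one enamine face and fixes C2 (ring C1, S); the existing β-centre is a spectator.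

Step 13
Reactants: 23 (2S,3S)-3-[3-bromo-2,6-bis(methoxymethoxy)phenyl]-2-{(1S)-1-[4-(methoxymethoxy)phenyl]-3-methylbut-3-en-1-yl}pent-4-enal
Product: 24 (1S,2S,6S)-2-[3-bromo-2,6-bis(methoxymethoxy)phenyl]-6-[4-(methoxymethoxy)phenyl]-4-methylcyclohex-3-ene-1-carbaldehyde
Conditions: second-generation Grubbs catalyst (5 mol%), CH2Cl2, 40 °C
Reagents that add atoms: none
Why: Ring-closing metathesis of the vinyl and isopropenyl groups forms the trisubstituted cyclohexene with loss of ethene under neutral conditions, so no stereocentre is touched.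

Step 14
Reactants: 24 (1S,2S,6S)-2-[3-bromo-2,6-bis(methoxymethoxy)phenyl]-6-[4-(methoxymethoxy)phenyl]-4-methylcyclohex-3-ene-1-carbaldehyde; 18 1,3-bis(methoxymethoxy)-2-(3-methylbut-2-en-1-yl)benzene
Product: 27 [2,4-bis(methoxymethoxy)-3-(3-methylbut-2-en-1-yl)phenyl]{(1S,2S,6S)-2-[3-bromo-2,6-bis(methoxymethoxy)phenyl]-6-[4-(methoxymethoxy)phenyl]-4-methylcyclohex-3-en-1-yl}methanol (both carbinol epimers), via aryllithium 25 (not isolated), via arylcerium dichloride 26 (not isolated)
Conditions: 18 (1.6 equiv), n-BuLi (1.5 equiv), TMEDA, THF, 0 °C, 2 h; CeCl3 (anhydrous), −78 °C; then 24, −78 °C; H2O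
Reagents that add atoms: none
Why: Second directed ortho-metalation, now at the ring C–H next to one MOM ether (chelation-driven ring lithiation is kinetically preferred over deprotonation of the prenyl CH2, and the arene is kept in excess so no n-BuLi remains), then transmetalation to cerium and 1,2-addition: the weakly basic arylcerium adds to the hindered α-branched aldehyde without enolising C1 or touching the aryl bromide; the new carbinol centre is uncontrolled and is destroyed in step 16.

Step 15
Reactants: 27 carbinol from step 14; 22 (2E)-3-[2,4-bis(methoxymethoxy)phenyl]-N-methoxy-N-methylprop-2-enamide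
Product: 31 (2E)-1-{3-[(1S,5S,6S)-6-{[2,4-bis(methoxymethoxy)-3-(3-methylbut-2-en-1-yl)phenyl](hydroxy)methyl}-5-[4-(methoxymethoxy)phenyl]-3-methylcyclohex-2-en-1-yl]-2,4-bis(methoxymethoxy)phenyl}-3-[2,4-bis(methoxymethoxy)phenyl]prop-2-en-1-one (both carbinol epimers), via lithium alkoxide 28 (not isolated), via dilithio species 29 (not isolated), via tetrahedral adduct 30 (not isolated)
Conditions: n-BuLi (2.1 equiv), THF, −78 °C; then 22, −78 → −20 °C; H2O
Reagents that add atoms: none
Why: Deprotonation of the hydroxyl, bromine–lithium exchange and Weinreb ketone synthesis: the chelated tetrahedral adduct stops at the enone; C1 is still at the carbinol level and so cannot epimerise under this base.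

Step 16
Reactants: 31 chalcone carbinol from step 15
Product: 32 heptakis(methoxymethyl) ether of the target: (2E)-1-{3-[(1S,5S,6S)-6-[2,4-bis(methoxymethoxy)-3-(3-methylbut-2-en-1-yl)benzoyl]-5-[4-(methoxymethoxy)phenyl]-3-methylcyclohex-2-en-1-yl]-2,4-bis(methoxymethoxy)phenyl}-3-[2,4-bis(methoxymethoxy)phenyl]prop-2-en-1-one
Conditions: Dess–Martin periodinane, CH2Cl2, 0 °C → rt
Reagents that add atoms: none
Why: Dess–Martin oxidation of the benzylic secondary alcohol is non-basic, so the now α-keto C1 centre (kinetic 1,2-trans/1,6-cis arrangement) is not epimerised; enone, prenyl and ring alkenes are inert.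

Step 17
Reactants: 32 heptakis(methoxymethyl) ether of the target
Product: 33 CNP0218862.3: (2E)-1-{3-[(1S,5S,6S)-6-[2,4-dihydroxy-3-(3-methylbut-2-en-1-yl)benzoyl]-5-(4-hydroxyphenyl)-3-methylcyclohex-2-en-1-yl]-2,4-dihydroxyphenyl}-3-(2,4-dihydroxyphenyl)prop-2-en-1-one
Conditions: HCl (3 M in MeOH), MeOH/THF, 0 °C → rt, stopped at full conversion
Reagents that add atoms: none
Why: Acid-catalysed acetal exchange removes all seven MOM groups as dimethoxymethane; short exposure at or below rt is used to avoid acid-mediated prenyl or ring-alkene cyclisation onto the free phenols and enolisation at C1.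

**Compound list**

1 | (E)-4-(4-hydroxyphenyl)but-3-en-2-one | CC(=O)/C=C/c1ccc(O)cc1 | starting material
2 | (E)-4-[4-(methoxymethoxy)phenyl]but-3-en-2-one | CC(=O)/C=C/c1ccc(OCOC)cc1 | intermediate
3 | dimethyl malonate | COC(=O)CC(=O)OC | starting material
4 | dimethyl 2-{(1S)-1-[4-(methoxymethoxy)phenyl]-3-oxobutyl}propanedioate | COC(=O)C(C(=O)OC)[C@H](CC(C)=O)c1ccc(OCOC)cc1 | intermediate
5 | methyl (3S)-3-[4-(methoxymethoxy)phenyl]-5-oxohexanoate | COC(=O)C[C@H](CC(C)=O)c1ccc(OCOC)cc1 | intermediate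
6 | methyl (3S)-3-[4-(methoxymethoxy)phenyl]-5-methylhex-5-enoate | COC(=O)C[C@H](CC(C)=C)c1ccc(OCOC)cc1 | intermediate
7 | diisobutylaluminium hemiacetal of ester 6 (O–Al(i-Bu)2 and OMe on the former ester carbon) | COC(O[Al](CC(C)C)CC(C)C)C[C@H](CC(C)=C)c1ccc(OCOC)cc1 | intermediate (not isolated)
8 | (3S)-3-[4-(methoxymethoxy)phenyl]-5-methylhex-5-enal | O=CC[C@H](CC(C)=C)c1ccc(OCOC)cc1 | intermediate
9 | 4-bromobenzene-1,3-diol | Oc1ccc(Br)c(O)c1 | starting material
10 | 1-bromo-2,4-bis(methoxymethoxy)benzene | COCOc1ccc(Br)c(OCOC)c1 | intermediate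
11 | prop-2-enal (acrolein) | C=CC=O | starting material
12 | [3-bromo-2,6-bis(methoxymethoxy)phenyl]lithium | [Li]c1c(OCOC)ccc(Br)c1OCOC | intermediate (not isolated)
13 | rac-1-[3-bromo-2,6-bis(methoxymethoxy)phenyl]prop-2-en-1-ol | C=CC(O)c1c(OCOC)ccc(Br)c1OCOC | intermediate
14 | benzene-1,3-diol (resorcinol) | Oc1cccc(O)c1 | starting material
15 | 1,3-bis(methoxymethoxy)benzene | COCOc1cccc(OCOC)c1 | intermediate
16 | 1-bromo-3-methylbut-2-ene | CC(C)=CCBr | starting material
17 | [2,6-bis(methoxymethoxy)phenyl]lithium | [Li]c1c(OCOC)cccc1OCOC | intermediate (not isolated)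
18 | 1,3-bis(methoxymethoxy)-2-(3-methylbut-2-en-1-yl)benzene | CC(C)=CCc1c(OCOC)cccc1OCOC | intermediate
19 | 2,4-dihydroxybenzaldehyde | O=Cc1ccc(O)cc1O | starting material
20 | 2,4-bis(methoxymethoxy)benzaldehyde | O=Cc1ccc(OCOC)cc1OCOC | intermediate
21 | diethyl {2-[methoxy(methyl)amino]-2-oxoethyl}phosphonate | CCOP(=O)(CC(=O)N(C)OC)OCC | starting material
22 | (2E)-3-[2,4-bis(methoxymethoxy)phenyl]-N-methoxy-N-methylprop-2-enamide | CON(C)C(=O)/C=C/c1ccc(OCOC)cc1OCOC | intermediate
23 | (2S,3S)-3-[3-bromo-2,6-bis(methoxymethoxy)phenyl]-2-{(1S)-1-[4-(methoxymethoxy)phenyl]-3-methylbut-3-en-1-yl}pent-4-enal | O=C[C@H]([C@@H](c1c(OCOC)ccc(Br)c1OCOC)C=C)[C@H](CC(C)=C)c1ccc(OCOC)cc1 | intermediate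
24 | (1S,2S,6S)-2-[3-bromo-2,6-bis(methoxymethoxy)phenyl]-6-[4-(methoxymethoxy)phenyl]-4-methylcyclohex-3-ene-1-carbaldehyde | O=C[C@@H]1[C@@H](c2c(OCOC)ccc(Br)c2OCOC)C=C(C)C[C@@H]1c1ccc(OCOC)cc1 | intermediate
25 | [2,4-bis(methoxymethoxy)-3-(3-methylbut-2-en-1-yl)phenyl]lithium | [Li]c1ccc(OCOC)c(CC=C(C)C)c1OCOC | intermediate (not isolated)
26 | [2,4-bis(methoxymethoxy)-3-(3-methylbut-2-en-1-yl)phenyl]cerium dichloride | Cl[Ce](Cl)c1ccc(OCOC)c(CC=C(C)C)c1OCOC | intermediate (not isolated)
27 | [2,4-bis(methoxymethoxy)-3-(3-methylbut-2-en-1-yl)phenyl]{(1S,2S,6S)-2-[3-bromo-2,6-bis(methoxymethoxy)phenyl]-6-[4-(methoxymethoxy)phenyl]-4-methylcyclohex-3-en-1-yl}methanol, both carbinol epimers | CC(C)=CCc1c(OCOC)ccc(C(O)[C@@H]2[C@@H](c3c(OCOC)ccc(Br)c3OCOC)C=C(C)C[C@@H]2c2ccc(OCOC)cc2)c1OCOC | intermediate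
28 | lithium alkoxide of 27 | CC(C)=CCc1c(OCOC)ccc(C(O[Li])[C@@H]2[C@@H](c3c(OCOC)ccc(Br)c3OCOC)C=C(C)C[C@@H]2c2ccc(OCOC)cc2)c1OCOC | intermediate (not isolated)
29 | dilithio species: lithium alkoxide of 27 carrying Li in place of Br | CC(C)=CCc1c(OCOC)ccc(C(O[Li])[C@@H]2[C@@H](c3c(OCOC)ccc([Li])c3OCOC)C=C(C)C[C@@H]2c2ccc(OCOC)cc2)c1OCOC | intermediate (not isolated)
30 | tetrahedral adduct of 29 and amide 22 (lithium N-methoxy-N-methyl hemiaminal alkoxide) | CC(C)=CCc1c(OCOC)ccc(C(O[Li])[C@@H]2[C@@H](c3c(OCOC)ccc(C(O[Li])(N(C)OC)/C=C/c4ccc(OCOC)cc4OCOC)c3OCOC)C=C(C)C[C@@H]2c2ccc(OCOC)cc2)c1OCOC | intermediate (not isolated)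
31 | chalcone carbinol (name as in step 15), both carbinol epimers | CC(C)=CCc1c(OCOC)ccc(C(O)[C@@H]2[C@@H](c3c(OCOC)ccc(C(=O)/C=C/c4ccc(OCOC)cc4OCOC)c3OCOC)C=C(C)C[C@@H]2c2ccc(OCOC)cc2)c1OCOC | intermediate
32 | heptakis(methoxymethyl) ether of the target (name as in step 16) | CC(C)=CCc1c(OCOC)ccc(C(=O)[C@@H]2[C@@H](c3c(OCOC)ccc(C(=O)/C=C/c4ccc(OCOC)cc4OCOC)c3OCOC)C=C(C)C[C@@H]2c2ccc(OCOC)cc2)c1OCOC | intermediate
33 | CNP0218862.3 (name as in step 17) | CC(C)=CCc1c(O)ccc(C(=O)[C@@H]2[C@@H](c3c(O)ccc(C(=O)/C=C/c4ccc(O)cc4O)c3O)C=C(C)C[C@@H]2c2ccc(O)cc2)c1O | target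

**Totals and risk**

Total step count: 17. Longest linear sequence: 11 steps (steps 1–5, then 12–17).

Three steps most likely to fail:

Step 12 (dual-catalytic α-allylation). The risks are a β-branched aldehyde, a di-ortho-alkoxy carbinol whose MOM oxygen could trap the allyl cation, and possible mismatch with the existing centre.

Step 15 (dianion formation and acylation on an advanced intermediate). The risks are incomplete exchange, proton quench and alkylation by butyl bromide. The fallback moves the enone construction to a neutral palladium-catalysed carbonylation after the ketone is in place. It sets out from 27 and comes back at 32, so step 16 is absorbed. Carbinol 27 is oxidised with Dess–Martin periodinane to the bromo ketone [2,4-bis(methoxymethoxy)-3-(3-methylbut-2-en-1-yl)phenyl]{(1S,2S,6S)-2-[3-bromo-2,6-bis(methoxymethoxy)phenyl]-6-[4-(methoxymethoxy)phenyl]-4-methylcyclohex-3-en-1-yl}methanone F1. Aldehyde 20 is converted by boron-Wittig olefination (CH2(Bpin)2, lithium 2,2,6,6-tetramethylpiperidide, THF) into 2-{(E)-2-[2,4-bis(methoxymethoxy)phenyl]ethenyl}-4,4,5,5-tetramethyl-1,3,2-dioxaborolane F2. Carbonylative Suzuki–Miyaura coupling of F1 with F2 (Pd(OAc)2, di(1-adamantyl)-n-butylphosphine, CO, K2CO3, toluene, 80 °C) gives 32.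

Step 17 (global deprotection). The risks are acid-mediated cyclisation of the prenyl group or the ring alkene onto free phenols, flavanone formation, and epimerisation at C1 to the probably more stable 1,2-cis/1,6-trans isomer. The fallback avoids Brønsted acid by exchanging the protecting groups. It sets out from 32 and comes back at 33. Treatment of 32 with TMSOTf and 2,2'-bipyridyl (MeCN, 0 °C → rt) converts the aryl MOM ethers into aryl silyl ethers, giving the heptakis(trimethylsilyl) ether of the target F3. This is hydrolysed with neutral aqueous methanol to 33.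

**Further compounds**

F1 | step 15 | [2,4-bis(methoxymethoxy)-3-(3-methylbut-2-en-1-yl)phenyl]{(1S,2S,6S)-2-[3-bromo-2,6-bis(methoxymethoxy)phenyl]-6-[4-(methoxymethoxy)phenyl]-4-methylcyclohex-3-en-1-yl}methanone | CC(C)=CCc1c(OCOC)ccc(C(=O)[C@@H]2[C@@H](c3c(OCOC)ccc(Br)c3OCOC)C=C(C)C[C@@H]2c2ccc(OCOC)cc2)c1OCOC
F2 | step 15 | 2-{(E)-2-[2,4-bis(methoxymethoxy)phenyl]ethenyl}-4,4,5,5-tetramethyl-1,3,2-dioxaborolane | CC1(C)OB(/C=C/c2ccc(OCOC)cc2OCOC)OC1(C)C
F3 | step 17 | heptakis(trimethylsilyl) ether of the target | CC(C)=CCc1c(O[Si](C)(C)C)ccc(C(=O)[C@@H]2[C@@H](c3c(O[Si](C)(C)C)ccc(C(=O)/C=C/c4ccc(O[Si](C)(C)C)cc4O[Si](C)(C)C)c3O[Si](C)(C)C)C=C(C)C[C@@H]2c2ccc(O[Si](C)(C)C)cc2)c1O[Si](C)(C)C
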